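Remark: 3-(benzyloxy)-4-methoxybenzaldehyde (the O-benzyl ether of isovanillin) is taken as a purchasable starting material, and racemic 2-isopropyloxirane is used because its one stereocentre is erased by the later oxidation to the ketone. Benzofuran numbering (O1, C2, C3, C3a, C4–C7, C7a) is applied to all ring-A intermediates, including the open-chain ones.

## Structural features

Moracin Q is an achiral 2-arylbenzofuran: benzo ring A (C3a, C4–C7, C7a) is fused to furan ring B (O1, C2, C3), and a 3,5-dihydroxyphenyl ring C sits on C2. Ring A is pentasubstituted: C4 carries a 3-methyl-2-oxobutyl chain, C5 a methoxy group and C6 a hydroxyl, so that only C7 keeps a hydrogen. There is no stereocentre and no stereogenic double bond, so the problem is one of regiochemistry and chemoselectivity only. The fragile elements are the three phenols, the enolisable ketone next to a benzylic CH2, and the C2=C3 bond of ring B, which can be reduced or attacked by electrophiles. Ring A is especially sensitive once its C7a oxygen is free, because it is then a 4-methoxyphenol that a strong oxidant would take to a quinone. The real difficulty is the carbon substituent at C4, wedged between C3a and the C5 methoxy group: electrophilic substitution and directed metalation of simple trioxygenated benzenes both go elsewhere. The key step exploits the fact that C3a and C4 are neighbours. In a C3a iodide whose other ortho position is the C7a oxygen, C4–H is the only ortho C–H, so a palladium/norbornene relay can alkylate C4 and then olefinate C3a in one operation, leaving the C7a oxygen ready for the later O1–C2 closure.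

## Logic of the disconnections

**13 ⇒ 12.** The three phenolic O–H bonds are traced back to O–CH2Ph bonds. The phenols could not pass through palladium catalysis and two oxidations unmasked, and benzyl ethers come off together in one neutral operation. The gain is that every earlier intermediate is a non-polar, oxidation-resistant ether. The demand is that hydrogenolysis spares the C2=C3 bond of ring B and the ketone.

**12 ⇒ 11.** The O1–C2 bond of ring B is cut. The C7a oxygen is already on ring A, and an ortho-hydroxy E-stilbene is exactly what a Heck termination delivers. The gain is that the heteroaromatic bicycle reduces to an open stilbene. The demand is a dehydrogenative C–O closure mild enough for a 4-methoxyphenol, which is why divalent palladium with benzoquinone is preferred to a quinone or hypervalent-iodine oxidant.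

**11 ⇒ 10 ⇒ 9.** Two functional-group changes are undone: the C7a hydroxyl goes back to its methoxymethyl ether and the ketone to the secondary alcohol. The acetal is needed as the single ortho substituent during the relay, and the alcohol is what epoxide opening gives. The gain is that 9 is the direct product of a three-component coupling. The demand is on the order of events: the alcohol must be oxidised before the phenol is freed, so that no hydroxyl able to add to the stilbene is present under acid or divalent palladium.

**9 ⇒ 5 + 8 + 7.** The C4–CH2 bond and the C3a–C3 bond are cut together. This is the only place where both crowded carbon substituents of ring A can be traced to one C–I bond and one C–H bond. The gain is the largest of the route: a pentasubstituted arene falls to a tetrasubstituted iodide, an epoxide that already carries the side-chain oxygen on the right carbon, and a styrene. The demand is that palladation occurs at a C–H bond flanked by a methoxy group, that the epoxide opens at its CH2 end, and that Heck termination outruns every other fate of the arylpalladium.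

**5 ⇒ 4 ⇒ 3 ⇒ 1.** The O–CH2OMe bond, the C3a–I bond and the C7a–O bond are cut in turn, the last by reading the phenol as the Baeyer–Villiger product of an aldehyde. The oxygen pattern of 1 already matches C5 and C6, and the formyl carbon marks C7a. The gain is a three-step access to 5 from a bulk chemical. The demand is that iodination of 3 goes ortho to the hydroxyl and para to the benzyloxy group.

**7 ⇒ 6.** The terminal C=CH2 bond is cut (Wittig), leading back to a commercial aldehyde. The only demand is complete methylenation.

## Other disconnections considered

**Alternative 1:** The cut is the C5–C6 bond of ring A, so the benzo ring is grown onto a finished 2-arylfuran. In the forward step the furan-3-yl acid A2 would be heated with Ac2O/NaOAc. Its mixed anhydride should lose acetic acid to give the dienylketene A3, whose ketene carbon bonds to the enol-ether terminus in a thermal six-electron electrocyclisation; enolisation and acetylation would give the C5 acetate A1.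
- In favour: every substituent of ring A is fixed by connectivity, so the crowded C4 position raises no site question. On this point the alternative is better than the chosen plan, which depends on palladation of a hindered C–H bond.
- In favour: ring B needs no oxidative closure, also a better point, and the C5 and C6 oxygens emerge differentiated.
- Against: A2 is a demanding 2,3,5-trisubstituted furan with an acid-sensitive enol ether and an α-prenylated acid, and it must survive hot acetic anhydride.
- Against: after A1 the acetate must be exchanged for a methyl ether, and the prenyl group turned into the isopropyl ketone (hydroboration–oxidation then alcohol oxidation, or epoxidation and Meinwald rearrangement) beside the C2=C3 bond. Hydrogenolysis cannot be brought forward because it would saturate the prenyl group.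
- Comparison: structurally it builds ring A where the chosen plan decorates a purchased ring. Mechanistically it is a metal-free pericyclic step and arguably the more predictable one. In step economy it is worse: about five operations after the key step against four, a precursor that by a reasonable count needs seven or more steps against three, and a side chain that arrives as an alkene and not at the alcohol level.

**Alternative 2:** The cut is the O1–C7a bond: ring B is closed by joining the ketone oxygen of a deoxybenzoin to an unfunctionalised arene carbon. In the forward step the deoxybenzoin A5 would be oxidised with FeCl3; the enol oxygen should bond to C7a, which is para to the C5 methoxy group, and rearomatisation would give the benzofuran ester A4.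
- In favour: C7a needs neither oxygen nor halogen beforehand, so the acetal protection, its removal and the separate oxidative closure of the chosen plan (steps 3, 7 and 8) have no counterpart. This is a real saving and a point where the alternative is better.
- In favour: the site is unambiguous because C4 is blocked, which makes it the equal of the chosen plan in site control, and iron is cheap.
- Against: FeCl3 is both a Lewis acid and a one-electron oxidant, so cleavage of benzyl ethers and oxidative coupling or chlorination of the electron-rich rings are conceivable.
- Against: the C4 chain arrives as an ester, and turning it into the isopropyl ketone takes two or three further steps, with the acidic arylacetic CH2 a liability.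
- Against: the contiguous C3a/C4/C5 pattern is not solved by the key step but pushed back into the synthesis of A5.
- Comparison: structurally both plans close ring B by a C–O bond, here from the carbon side of C7a. Mechanistically this is a radical-cation or iron-enolate closure against an organometallic relay. In step economy the post-closure sequence is about equal, but the route to A5 is expected to be longer than the three steps to 5.

**Alternative 3:** The cut is the C2=C3 bond. In the forward step the phosphonium salt A7 would be treated with Et3N in hot toluene; the benzylic ylide should attack the neighbouring aryl ester carbonyl, and collapse of the oxaphosphetane would form the C2=C3 bond and close ring B, giving the prenyl benzofuran A6.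
- In favour: this is a thoroughly tested, non-oxidative and nearly neutral closure for 2-arylbenzofurans, so ring A is never exposed to an oxidant as a free phenol. That is better than step 8 of the chosen plan.
- In favour: ring C enters as a simple aroyl unit, equal in convenience to 7.
- Against: A7 needs ring A already carrying the adjacent CH2P, prenyl and methoxy groups, so the hard substitution problem is again moved into the precursor.
- Against: acyl transfer to the ylide carbon can divert material to a 3-aroylbenzofuran.
- Against: the prenyl group must still be converted into the ketone in two chemoselective steps before hydrogenolysis.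
- Comparison: structurally it forms one ring bond where the chosen key step forms two skeletal bonds and no ring. Mechanistically it is the safer closure. In step economy it is worse: about three steps after the key step but a long precursor synthesis, against nine steps in all for the chosen plan.

Key step: step 5

## Route

**Step 1**
Reactants: 1 3-(benzyloxy)-4-methoxybenzaldehyde
Product: 3 3-(benzyloxy)-4-methoxyphenol, via aryl formate 2 (not isolated)
Conditions: mCPBA, CH2Cl2, 0 °C → rt; aq. NaHCO3 wash; then K2CO3 (cat.), MeOH, rt
Reagents that add atoms: meta-chloroperoxybenzoic acid (mCPBA), O=C(OO)c1cccc(Cl)c1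
Why: Baeyer–Villiger (Dakin-type) oxidation of an electron-rich benzaldehyde: the aryl group, activated by the para methoxy group, migrates to oxygen to give formate 2, and methanolysis frees the phenol; the benzyl and methyl ethers are inert.

**Step 2**
Reactants: 3 3-(benzyloxy)-4-methoxyphenol
Product: 4 5-(benzyloxy)-2-iodo-4-methoxyphenol
Conditions: NIS (1.0 equiv), MeCN, −10 → 0 °C, dark
Reagents that add atoms: N-iodosuccinimide, O=C1CCC(=O)N1I
Why: Electrophilic aromatic iodination; the position ortho to the hydroxyl and para to the benzyloxy group is doubly activated and unhindered, whereas the site between the two oxygens is crowded and the site beside the methoxy group is activated by one oxygen only.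

**Step 3**
Reactants: 4 5-(benzyloxy)-2-iodo-4-methoxyphenol
Product: 5 1-(benzyloxy)-4-iodo-2-methoxy-5-(methoxymethoxy)benzene
Conditions: MOMCl, i-Pr2NEt, CH2Cl2, 0 °C → rt
Reagents that add atoms: chloromethyl methyl ether, COCCl
Why: O-alkylation of the phenoxide with an α-chloro ether gives the methoxymethyl acetal, a small base-stable group that supplies the single ortho substituent the relay needs and keeps the C7a oxygen out of the palladium chemistry.

**Step 4**
Reactants: 6 3,5-bis(benzyloxy)benzaldehyde
Product: 7 1,3-bis(benzyloxy)-5-ethenylbenzene
Conditions: Ph3PCH3Br, KOt-Bu, THF, 0 °C → rt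
Reagents that add atoms: methyltriphenylphosphonium bromide, C[P+](c1ccccc1)(c1ccccc1)c1ccccc1.[Br-]
Why: Wittig methylenation of a non-enolisable aromatic aldehyde with the unstabilised ylide; the benzyl ethers are untouched.

**Step 5**
Reactants: 5 1-(benzyloxy)-4-iodo-2-methoxy-5-(methoxymethoxy)benzene; 8 2-isopropyloxirane (racemic); 7 1,3-bis(benzyloxy)-5-ethenylbenzene
Product: 9 rac-1-{3-(benzyloxy)-6-[(E)-2-(3,5-bis(benzyloxy)phenyl)ethenyl]-2-methoxy-5-(methoxymethoxy)phenyl}-3-methylbutan-2-ol
Conditions: Pd(OAc)2 (10 mol %), XPhos (20 mol %), potassium 5-norbornene-2-carboxylate (1 equiv), K2CO3 (2 equiv), 8 (3 equiv), 7 (1.3 equiv), NMP, 70 °C, sealed vessel, Ar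
Reagents that add atoms: none
Why: Zerovalent palladium, formed in the flask from Pd(OAc)2 and the phosphine, inserts into the C3a–I bond of 5; the norbornene mediator then inserts syn into the aryl–palladium bond, and carboxylate-assisted palladation of C4–H, the only ortho C–H, closes the five-membered aryl–norbornyl palladacycle. This electron-rich divalent palladacycle opens 8 at its unhindered CH2 terminus in an SN2-type oxidative addition to tetravalent palladium, and C(sp2)–C(sp3) reductive elimination forms the C4–CH2 bond. With both positions ortho to palladium now substituted (the C7a acetal oxygen and the new chain), steric pressure drives β-carbon elimination of the norbornene, and the resulting divalent arylpalladium inserts 7 and undergoes syn β-hydride elimination to form the C3a–C3 bond, after which carbonate returns zerovalent palladium. The closest known reaction type is the Catellani ortho-alkylation of aryl iodides with epoxides terminated by a Heck coupling. No ring is closed. The one stereocentre of 9, the carbinol carbon, is carried over untouched from racemic 8 because only the CH2 carbon of the epoxide is attacked, so 9 is racemic, which is harmless since step 6 removes that centre. Three selectivities are needed: the site is secured by C4–H being the sole ortho C–H, the epoxide regiochemistry by the steric difference between its CH2 and CH(i-Pr) carbons, and the E geometry by the syn-insertion/syn-elimination course of the Heck step with the two aryl groups anti; premature Heck coupling of the first arylpalladium is held back by the faster insertion of the strained norbornene and by keeping 7 close to stoichiometric.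

**Step 6**
Reactants: 9 rac-1-{3-(benzyloxy)-6-[(E)-2-(3,5-bis(benzyloxy)phenyl)ethenyl]-2-methoxy-5-(methoxymethoxy)phenyl}-3-methylbutan-2-ol
Product: 10 1-{3-(benzyloxy)-6-[(E)-2-(3,5-bis(benzyloxy)phenyl)ethenyl]-2-methoxy-5-(methoxymethoxy)phenyl}-3-methylbutan-2-one
Conditions: Dess–Martin periodinane, CH2Cl2, 0 °C → rt
Reagents that add atoms: none
Why: Dess–Martin oxidation of a secondary alcohol under near-neutral conditions that leave the acetal, the benzyl ethers and the stilbene alone; it removes the only stereocentre and is placed before deprotection so that no free alcohol can add to the stilbene later.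

**Step 7**
Reactants: 10 1-{3-(benzyloxy)-6-[(E)-2-(3,5-bis(benzyloxy)phenyl)ethenyl]-2-methoxy-5-(methoxymethoxy)phenyl}-3-methylbutan-2-one
Product: 11 1-{3-(benzyloxy)-6-[(E)-2-(3,5-bis(benzyloxy)phenyl)ethenyl]-5-hydroxy-2-methoxyphenyl}-3-methylbutan-2-one
Conditions: 2 M HCl (aq.), MeOH/THF, 45 °C
Reagents that add atoms: none
Why: Acid-catalysed transacetalisation of the aryl methoxymethyl ether to methanol frees the C7a phenol; dilute acid at this temperature should leave the benzyl ethers, the ketone and the stilbene unchanged.

**Step 8**
Reactants: 11 1-{3-(benzyloxy)-6-[(E)-2-(3,5-bis(benzyloxy)phenyl)ethenyl]-5-hydroxy-2-methoxyphenyl}-3-methylbutan-2-one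
Product: 12 1-{6-(benzyloxy)-2-[3,5-bis(benzyloxy)phenyl]-5-methoxy-1-benzofuran-4-yl}-3-methylbutan-2-one
Conditions: PdCl2(MeCN)2 (10 mol %), 1,4-benzoquinone (1.5 equiv), 1,4-dioxane, 80 °C
Reagents that add atoms: none
Why: Wacker-type oxidative cyclisation: the phenol oxygen attacks the palladium-bound alkene at C2 (anti oxypalladation), which places C2–H syn to palladium, and β-hydride elimination gives the aromatic ring B; benzoquinone reoxidises zerovalent palladium and is too weak an oxidant to attack the 4-methoxyphenol.

**Step 9**
Reactants: 12 1-{6-(benzyloxy)-2-[3,5-bis(benzyloxy)phenyl]-5-methoxy-1-benzofuran-4-yl}-3-methylbutan-2-one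
Product: 13 moracin Q, 1-[2-(3,5-dihydroxyphenyl)-6-hydroxy-5-methoxy-1-benzofuran-4-yl]-3-methylbutan-2-one
Conditions: H2 (1 atm), 10% Pd/C, EtOAc/MeOH, rt
Reagents that add atoms: none
Why: Catalytic hydrogenolysis of the three aryl benzyl ethers; at one atmosphere the heteroaromatic C2=C3 bond and the non-conjugated ketone should react far more slowly, and the reaction is stopped once three equivalents of hydrogen are taken up.

## Compound list

1 | 3-(benzyloxy)-4-methoxybenzaldehyde | COc1ccc(C=O)cc1OCc1ccccc1 | starting material
2 | 3-(benzyloxy)-4-methoxyphenyl formate | COc1ccc(OC=O)cc1OCc1ccccc1 | intermediate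
3 | 3-(benzyloxy)-4-methoxyphenol | COc1ccc(O)cc1OCc1ccccc1 | intermediate
4 | 5-(benzyloxy)-2-iodo-4-methoxyphenol | COc1cc(I)c(O)cc1OCc1ccccc1 | intermediate
5 | 1-(benzyloxy)-4-iodo-2-methoxy-5-(methoxymethoxy)benzene | COCOc1cc(OCc2ccccc2)c(OC)cc1I | intermediate
6 | 3,5-bis(benzyloxy)benzaldehyde | O=Cc1cc(OCc2ccccc2)cc(OCc2ccccc2)c1 | starting material
7 | 1,3-bis(benzyloxy)-5-ethenylbenzene | C=Cc1cc(OCc2ccccc2)cc(OCc2ccccc2)c1 | intermediate
8 | 2-isopropyloxirane (racemic) | CC(C)C1CO1 | starting material
9 | rac-1-{3-(benzyloxy)-6-[(E)-2-(3,5-bis(benzyloxy)phenyl)ethenyl]-2-methoxy-5-(methoxymethoxy)phenyl}-3-methylbutan-2-ol | COCOc1cc(OCc2ccccc2)c(OC)c(CC(O)C(C)C)c1/C=C/c1cc(OCc2ccccc2)cc(OCc2ccccc2)c1 | intermediate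
10 | 1-{3-(benzyloxy)-6-[(E)-2-(3,5-bis(benzyloxy)phenyl)ethenyl]-2-methoxy-5-(methoxymethoxy)phenyl}-3-methylbutan-2-one | COCOc1cc(OCc2ccccc2)c(OC)c(CC(=O)C(C)C)c1/C=C/c1cc(OCc2ccccc2)cc(OCc2ccccc2)c1 | intermediate
11 | 1-{3-(benzyloxy)-6-[(E)-2-(3,5-bis(benzyloxy)phenyl)ethenyl]-5-hydroxy-2-methoxyphenyl}-3-methylbutan-2-one | COc1c(OCc2ccccc2)cc(O)c(/C=C/c2cc(OCc3ccccc3)cc(OCc3ccccc3)c2)c1CC(=O)C(C)C | intermediate
12 | 1-{6-(benzyloxy)-2-[3,5-bis(benzyloxy)phenyl]-5-methoxy-1-benzofuran-4-yl}-3-methylbutan-2-one | COc1c(OCc2ccccc2)cc2oc(-c3cc(OCc4ccccc4)cc(OCc4ccccc4)c3)cc2c1CC(=O)C(C)C | intermediate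
13 | moracin Q, 1-[2-(3,5-dihydroxyphenyl)-6-hydroxy-5-methoxy-1-benzofuran-4-yl]-3-methylbutan-2-one | COc1c(O)cc2oc(-c3cc(O)cc(O)c3)cc2c1CC(=O)C(C)C | target

## Step count and risk

Total step count: 9. Longest linear sequence: 8 (steps 1, 2, 3, 5, 6, 7, 8, 9); step 4 is a one-step side branch.

**Step 5 (key step).** The most likely failure is slow palladation of C4–H beside the methoxy group. The arylpalladium could then leak into direct Heck coupling without alkylation, into norbornene-retaining products, or into closure of the new alkoxide onto the ipso carbon before 7 inserts. The fallback sets out from 5 and returns at 9, forming the same two bonds in two separate operations. 5 would be deprotonated at C4–H, the position acidified by the flanking iodine and methoxy group, with LiN(i-Pr)2 in THF at −78 °C. The aryl anion would open 8 at its CH2 terminus in the presence of BF3·OEt2 at −78 °C, giving rac-1-[3-(benzyloxy)-6-iodo-2-methoxy-5-(methoxymethoxy)phenyl]-3-methylbutan-2-ol F1. A conventional Mizoroki–Heck coupling of F1 with 7 (Pd(OAc)2, P(o-tolyl)3, Et3N, DMF, 100 °C) would then give 9.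

**Step 8.** The electron-rich phenol ring could be oxidised in competition with the alkene, or the catalyst could be lost as palladium metal before turnover, because the 5-endo oxypalladation of a hindered stilbene is slow. The fallback sets out from 11 and returns at 12, replacing the metal-catalysed dehydrogenation by an electrophile-induced closure and elimination. 11 would be treated with I2 and NaHCO3 in MeCN at 0 °C; iodonium formation on the stilbene and anti attack of the phenol oxygen at C2 should give the 2,3-trans iodide rac-1-{(2R,3S)-6-(benzyloxy)-2-[3,5-bis(benzyloxy)phenyl]-3-iodo-5-methoxy-2,3-dihydro-1-benzofuran-4-yl}-3-methylbutan-2-one F2. DBU in warm toluene would then remove HI from this benzylic iodide to give 12.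

**Step 9.** Over-reduction of the C2=C3 bond of ring B, or stalling before the third benzyl ether is cleaved, are the likely problems, since the catalyst must distinguish benzylic C–O bonds from a styrene-like double bond. The fallback sets out from 12 and returns at 13 and is non-reductive: BCl3 with pentamethylbenzene as cation scavenger in CH2Cl2 at −78 °C should cleave the three benzyl ethers while sparing the methyl ether, the ketone and ring B. It makes no new compound (entry F0).

**Step 2.** The iodinating agent could oxidise the 4-alkoxyphenol instead of substituting it, or iodinate a second time at the position between the two oxygens, because the free phenol is both very electron-rich and a hydroquinone monoether. The fallback sets out from 3 and returns at 5, reversing the order so that an aryl ether and not a free phenol is iodinated. 3 would be protected with MOMCl and i-Pr2NEt to give 2-(benzyloxy)-1-methoxy-4-(methoxymethoxy)benzene F3. NIS in MeCN at rt should then iodinate F3 para to the benzyloxy group, the position between the two acetal-type oxygens being the more hindered, to give 5 directly, bypassing 4.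

## Further compounds

F1 | step 5 | rac-1-[3-(benzyloxy)-6-iodo-2-methoxy-5-(methoxymethoxy)phenyl]-3-methylbutan-2-ol | COCOc1cc(OCc2ccccc2)c(OC)c(CC(O)C(C)C)c1I
F2 | step 8 | rac-1-{(2R,3S)-6-(benzyloxy)-2-[3,5-bis(benzyloxy)phenyl]-3-iodo-5-methoxy-2,3-dihydro-1-benzofuran-4-yl}-3-methylbutan-2-one (2,3-trans) | I[C@@H]1[C@@H](c2cc(OCc3ccccc3)cc(OCc3ccccc3)c2)Oc2cc(OCc3ccccc3)c(OC)c(CC(=O)C(C)C)c21
F0 | step 9 | none | none
F3 | step 2 | 2-(benzyloxy)-1-methoxy-4-(methoxymethoxy)benzene | COCOc1ccc(OC)c(OCc2ccccc2)c1
A1 | alternative 1 | 6-(benzyloxy)-2-[3,5-bis(benzyloxy)phenyl]-4-(3-methylbut-2-enyl)benzofuran-5-yl acetate | CC(C)=CCc1c(OC(C)=O)c(OCc2ccccc2)cc2oc(-c3cc(OCc4ccccc4)cc(OCc4ccccc4)c3)cc12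
A2 | alternative 1 | rac-2-{5-[3,5-bis(benzyloxy)phenyl]-2-[(E)-2-(benzyloxy)ethenyl]furan-3-yl}-5-methylhex-4-enoic acid | CC(C)=CCC(C(=O)O)c1cc(-c2cc(OCc3ccccc3)cc(OCc3ccccc3)c2)oc1/C=C/OCc1ccccc1
A3 | alternative 1 | 2-{5-[3,5-bis(benzyloxy)phenyl]-2-[(E)-2-(benzyloxy)ethenyl]furan-3-yl}-5-methylhexa-1,4-dien-1-one (dienylketene) | CC(C)=CCC(=C=O)c1cc(-c2cc(OCc3ccccc3)cc(OCc3ccccc3)c2)oc1/C=C/OCc1ccccc1
A4 | alternative 2 | methyl 2-{6-(benzyloxy)-2-[3,5-bis(benzyloxy)phenyl]-5-methoxybenzofuran-4-yl}acetate | COC(=O)Cc1c(OC)c(OCc2ccccc2)cc2oc(-c3cc(OCc4ccccc4)cc(OCc4ccccc4)c3)cc12
A5 | alternative 2 | methyl 2-{3-(benzyloxy)-6-{2-[3,5-bis(benzyloxy)phenyl]-2-oxoethyl}-2-methoxyphenyl}acetate | COC(=O)Cc1c(OC)c(OCc2ccccc2)ccc1CC(=O)c1cc(OCc2ccccc2)cc(OCc2ccccc2)c1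
A6 | alternative 3 | 6-(benzyloxy)-2-[3,5-bis(benzyloxy)phenyl]-5-methoxy-4-(3-methylbut-2-enyl)benzofuran | COc1c(OCc2ccccc2)cc2oc(-c3cc(OCc4ccccc4)cc(OCc4ccccc4)c3)cc2c1CC=C(C)C
A7 | alternative 3 | {[4-(benzyloxy)-2-{[3,5-bis(benzyloxy)benzoyl]oxy}-5-methoxy-6-(3-methylbut-2-en-1-yl)phenyl]methyl}triphenylphosphonium bromide | COc1c(OCc2ccccc2)cc(OC(=O)c2cc(OCc3ccccc3)cc(OCc3ccccc3)c2)c(C[P+](c2ccccc2)(c2ccccc2)c2ccccc2)c1CC=C(C)C.[Br-]
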